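**Plan**

1. Retrosynthesis: remove the 4-hydroxybenzoate at O6 and the C8=C9 unsaturation, and return C6–OH to a ketone. The C6/C10 dicarbonyl pair is then the retron of a glycol cleavage, so C6–C10 is reconnected to a cyclobutane-1,2-diol, whose bonds C10–C1 and C6–C5 are cut last.
2. Forward: ring A is bought as 3-methylcyclopent-2-enone. An enone–alkene (2+2) photocycloaddition with a symmetric cyclopentene-1,2-diol bis-silyl ether forms C10–C1 and C6–C5 at once. C4 is elaborated on the rigid tricycle, and Pb(OAc)4 scission of C6–C10 then merges the cyclobutane and the second cyclopentane into the seven-membered ring B.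
3. Enabling feature: C6 and C10, the two ring-B carbons attached to the fusion bond C5–C1, both carry oxygen (a 1,4-dioxygen pattern = latent enediol), and C4 next to C5 carries oxygen (latent enone carbonyl of ring A).
4. Stereochemistry: C1 is set in the photocycloaddition and made absolute by a CBS kinetic resolution. C4 is relayed from C1 by exo-face epoxidation of the cis-bicyclo[3.2.0] unit, C5 by thermodynamic epimerisation to the trans fusion, and C6 by hydride delivery from the C4 hydroxyl.
5. End game: site-selective esterification at O6, IBX dehydrogenation to the C8=C9 enone, phenol unmasking.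

Key step: step 2

Remark (numbering): daucane numbering is used throughout. C1 is the methyl-bearing fusion carbon, C2/C3 the ring-A methylenes, C4 the carbinol carbon, C5 the fusion CH, C6 the acyloxy carbon, C7 a CH2, C8 the methyl-bearing carbon, C9 the CH and C10 the ketone carbon; β is the face of the C1 methyl.
Remark (chemistry): minor photoadduct diastereomers (syn arrangement across the cyclobutane, C8 epimer) are carried along, because C6 and C10 become carbonyl carbons in step 8 and C8 becomes sp2 in step 12. Structures show the expected major isomer.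
Remark (supply): 4-(tert-butyldimethylsilyloxy)benzoic acid 15 is taken as a catalogue compound.

Step 1
Reactants: 1 dimethyl 3-methylglutarate
Product: 2 4-methyl-1,2-bis(trimethylsilyloxy)cyclopent-1-ene
Conditions: Na (4.2 equiv), Me3SiCl (4.5 equiv), toluene, reflux; filter, distil
Reagents that add atoms: chlorotrimethylsilane, C[Si](C)(C)Cl
Why: Acyloin condensation in its Rühlmann variant, in which the five-membered sodium enediolate is silylated as it forms so that Dieckmann and aldol side reactions are suppressed; the product has a mirror plane and no stereocentre.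

Step 2
Reactants: 2 4-methyl-1,2-bis(trimethylsilyloxy)cyclopent-1-ene, 3 3-methylcyclopent-2-en-1-one
Product: 4 racemic cis-anti-cis photoadduct (6,9-dimethyl-1,7-bis(trimethylsilyloxy)tricyclo[5.3.0.0(2,6)]decan-3-one)
Conditions: hν (medium-pressure Hg lamp, Pyrex filter, λ > 300 nm), 2 (4 equiv), degassed hexane, −20 °C
Reagents that add atoms: none
Why: Enone–alkene (2+2) photocycloaddition, the cyclobutane-forming half of the known photocycloaddition/glycol-cleavage ring expansion with 1,2-bis(silyloxy)cycloalkenes: n→π* excitation of 3 and intersystem crossing give the enone triplet, which bonds to the electron-rich olefin 2 to give a triplet 1,4-diradical that collapses after spin inversion, so that C10–C1 and C6–C5 are made in the same event. The only ring closed is the four-membered ring C1–C5–C6–C10; it closes by radical–radical coupling of the 1,4-diradical (a stepwise, formally π2+π2 photochemical closure) and is necessarily cis-fused to both five-membered rings. Of the new stereocentres, C1 (quaternary) and C5 are tied cis by the geometry of the cyclopentenone, C6 and C10 are cis because they come from a ring olefin and should sit anti to ring A for steric reasons, and the C8 methyl should end up exo because the enone approaches anti to it. The selectivity the step needs is regiochemical (C1 must join one enediol carbon and C5 the other) and is guaranteed by the mirror plane of 2, which makes its two olefinic carbons equivalent; cross-addition over enone dimerisation is secured by excess 2 and by light that only 3 absorbs. Only C1 has to survive: C5 is corrected in step 9, C6 and C10 become carbonyl carbons in step 8 and C8 becomes sp2 in step 12, and the strain stored here drives step 8.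

Step 3
Reactants: 4 racemic photoadduct
Product: 5 (1S)-enantiomer of the photoadduct ketone
Conditions: (R)-2-methyl-CBS-oxazaborolidine [(R)-1-methyl-3,3-diphenyltetrahydro-1H,3H-pyrrolo[1,2-c][1,3,2]oxazaborole] (0.2 equiv), BH3·SMe2 (0.35 equiv), THF, −20 °C, stopped just past half conversion; MeOH; chromatography
Reagents that add atoms: none
Why: Kinetic resolution by Corey–Bakshi–Shibata reduction: with the branched C5 arm as the large group, the hydride trajectory preferred by the (R)-catalyst coincides with the open exo face only in the unwanted enantiomer, which should be reduced to the endo alcohol and removed, leaving 5 and thereby fixing C1 in the absolute sense.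

Step 4
Reactants: 5 (1S)-photoadduct ketone
Product: 7 C3=C4 enol triflate, via potassium C3-enolate 6 (not isolated)
Conditions: KN(SiMe3)2, THF, −78 °C; PhNTf2, −78 → 0 °C
Reagents that add atoms: N-phenylbis(trifluoromethanesulfonimide), O=S(=O)(N(c1ccccc1)S(=O)(=O)C(F)(F)F)C(F)(F)F
Why: Kinetic enolisation and O-sulfonylation: the base should remove a proton from the C3 methylene and not from the hindered C5 methine at the cyclobutane fusion, and the intact silyl ethers exclude retro-aldol opening of the four-membered ring.

Step 5
Reactants: 7 enol triflate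
Product: 8 4-isopropyl-3-ene (bis-TMS ether)
Conditions: i-PrMgCl (1.5 equiv), Fe(acac)3 (5 mol%), THF/NMP, −30 °C
Reagents that add atoms: isopropylmagnesium chloride, CC(C)[Mg]Cl
Why: Iron-catalysed Kumada-type cross-coupling of an alkenyl triflate with a secondary alkyl Grignard reagent, fast enough at low temperature that isomerisation of the isopropyl group and attack on the silyl ethers should not compete; no stereocentre is formed.

Step 6
Reactants: 8 4-isopropyl-3-ene
Product: 9 3β,4β-epoxide (exo)
Conditions: mCPBA, NaHCO3, CH2Cl2, 0 °C
Reagents that add atoms: meta-chloroperbenzoic acid, O=C(OO)c1cccc(Cl)c1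
Why: Prilezhaev epoxidation on the convex (exo) face of the cis-bicyclo[3.2.0]heptene, the face of the C1 methyl and H5, because the concave face is screened by the cyclobutane and its OTMS groups; this puts the C4 oxygen cis to the C1 methyl as in the target, and the buffer prevents acid-induced cyclobutylcarbinyl rearrangement.

Step 7
Reactants: 9 exo-epoxide
Product: 10 4β-hydroxy-4α-isopropyl tricycle (bis-TMS ether)
Conditions: LiBHEt3 (3 equiv), THF, 0 → 50 °C; H2O
Reagents that add atoms: none
Why: Reductive epoxide opening by lithium triethylborohydride with SN2 hydride delivery at the secondary C3 (the reagent of choice for hindered epoxides that require endo attack), so the C4–O bond is untouched and the configuration set in step 6 is kept in the tertiary alcohol.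

Step 8
Reactants: 10 tertiary alcohol
Product: 12 cis-fused 4β-hydroxy-5β-H-daucane-6,10-dione, via cyclobutane-1,2-diol triol 11 (not isolated)
Conditions: K2CO3, MeOH, 0 °C; solvent exchange; Pb(OAc)4, CH2Cl2/pyridine, 0 °C
Reagents that add atoms: none
Why: Silyl ether methanolysis followed by Criegee glycol cleavage: the cis di-tertiary cyclobutanediol readily forms the cyclic lead diester, and scission of C6–C10 is driven by release of the four-membered ring strain, merging the cyclobutane and the second cyclopentane into the seven-membered 1,4-diketone; C6 and C10 lose stereogenicity while C1, C4 and C5 are untouched.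

Step 9
Reactants: 12 cis-fused diketone
Product: 13 trans-fused 4β-hydroxy-5α-H-daucane-6,10-dione
Conditions: DBU (0.5 equiv), toluene, 60 °C
Reagents that add atoms: none
Why: Base-mediated epimerisation through the C5–C6 enol(ate): C5 is the only enolisable stereocentre, and inversion exchanges the flanking C10/isopropyl pair for the smaller methyl/hydroxyl pair and allows an O4–H···O=C6 hydrogen bond, so the trans fusion should be favoured under thermodynamic control; the weak amine base keeps the tertiary alkoxide, and hence retro-aldol cleavage, at a minimum.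

Step 10
Reactants: 13 trans-fused diketone
Product: 14 4β,6α-dihydroxy-5α-H-daucan-10-one
Conditions: Me4NBH(OAc)3, MeCN/AcOH (1:1), −30 → −20 °C
Reagents that add atoms: none
Why: Evans–Saksena hydroxyl-directed reduction: the C4 hydroxyl displaces an acetate on boron and the resulting alkoxyborohydride delivers hydride intramolecularly to the β face of the C6 carbonyl, setting the 6α-hydroxyl; the C10 ketone has no hydroxyl within reach (O4 is trans to C10 on ring A) and the reagent leaves such ketones alone.

Step 11
Reactants: 14 diol, 15 4-(tert-butyldimethylsilyloxy)benzoic acid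
Product: 16 6α-[4-(tert-butyldimethylsilyloxy)benzoyloxy]-4β-hydroxy-5α-H-daucan-10-one
Conditions: DCC, DMAP, CH2Cl2, 0 °C → rt
Reagents that add atoms: none
Why: Steglich esterification, in which only the secondary C6 hydroxyl should be acylated while the tertiary C4 hydroxyl is inert, the same site selectivity being known for the 4,6-diol of this skeleton; no stereocentre is touched.

Step 12
Reactants: 16 saturated keto ester
Product: 17 6α-[4-(tert-butyldimethylsilyloxy)benzoyloxy]-4β-hydroxydauc-8-en-10-one
Conditions: IBX (2 equiv), DMSO/fluorobenzene, 65 °C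
Reagents that add atoms: none
Why: IBX-mediated α,β-dehydrogenation of a ketone: C10 can enolise only towards C9 because C1 is quaternary, so the double bond must form between C9 and C8, giving the β-methyl enone and erasing the C8 stereocentre; the phenol stays silylated because free phenols are oxidised by IBX.

Step 13
Reactants: 17 silyl-protected enone ester
Product: 18 target, (3R,3aS,4S,8aS)-3-hydroxy-6,8a-dimethyl-8-oxo-3-(propan-2-yl)-1,2,3,3a,4,5,8,8a-octahydroazulen-4-yl 4-hydroxybenzoate
Conditions: HF·pyridine, THF/pyridine, 0 °C
Reagents that add atoms: none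
Why: Fluoride cleavage of the aryl silyl ether under mildly acidic conditions, preferred to a basic deprotection because the enone could lose the C6 acyloxy group by vinylogous β-elimination through its dienolate; no stereocentre is affected.

**Compound list**

1 | dimethyl 3-methylglutarate (dimethyl 3-methylpentanedioate) | COC(=O)CC(C)CC(=O)OC | starting material
2 | 4-methyl-1,2-bis(trimethylsilyloxy)cyclopent-1-ene (achiral) | CC1CC(O[Si](C)(C)C)=C(O[Si](C)(C)C)C1 | intermediate
3 | 3-methylcyclopent-2-en-1-one | CC1=CC(=O)CC1 | starting material
4 | racemic photoadduct, 6,9-dimethyl-1,7-bis(trimethylsilyloxy)tricyclo[5.3.0.0(2,6)]decan-3-one: C4 ketone; cyclobutane C1–C5–C6–C10 on the α face of ring A (1β-Me, 5β-H); 6- and 10-OTMS cis to each other, second cyclopentane anti to ring A; 8-Me exo; racemate (SMILES shows the enantiomer carried on) | C[C@]12CCC(=O)[C@H]1[C@]3(O[Si](C)(C)C)C[C@@H](C)C[C@]23O[Si](C)(C)C | intermediate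
5 | (1S)-enantiomer of 4 (target configuration at the quaternary C1) | C[C@]12CCC(=O)[C@H]1[C@]3(O[Si](C)(C)C)C[C@@H](C)C[C@]23O[Si](C)(C)C | intermediate
6 | potassium C3=C4 enolate of 5 | C[C@]12CC=C([O-])[C@H]1[C@]3(O[Si](C)(C)C)C[C@@H](C)C[C@]23O[Si](C)(C)C.[K+] | intermediate (not isolated)
7 | C3=C4 enol triflate of 5 | C[C@]12CC=C(OS(=O)(=O)C(F)(F)F)[C@H]1[C@]3(O[Si](C)(C)C)C[C@@H](C)C[C@]23O[Si](C)(C)C | intermediate
8 | 4-isopropyl-3-ene tricycle (bis-TMS ether) | C[C@]12CC=C(C(C)C)[C@H]1[C@]3(O[Si](C)(C)C)C[C@@H](C)C[C@]23O[Si](C)(C)C | intermediate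
9 | 3β,4β-epoxide of 8 (exo; oxygen cis to the C1 methyl and H5) | C[C@]12C[C@@H]3O[C@]3(C(C)C)[C@H]1[C@]4(O[Si](C)(C)C)C[C@@H](C)C[C@]24O[Si](C)(C)C | intermediate
10 | 4β-hydroxy-4α-isopropyl tricycle (6,10-bis-TMS ether; 1β-Me, 5β-H) | C[C@]12CC[C@@](O)(C(C)C)[C@H]1[C@]3(O[Si](C)(C)C)C[C@@H](C)C[C@]23O[Si](C)(C)C | intermediate
11 | 4β,6,10-triol (cis-cyclobutane-1,2-diol) | C[C@]12CC[C@@](O)(C(C)C)[C@H]1[C@]3(O)C[C@@H](C)C[C@]23O | intermediate (not isolated)
12 | cis-fused 4β-hydroxy-4α-isopropyl-1β,8α-dimethyl-5β-H-hydroazulene-6,10-dione (4β-hydroxy-5β-H-daucane-6,10-dione) | C[C@H]1CC(=O)[C@@]2(C)CC[C@@](O)(C(C)C)[C@H]2C(=O)C1 | intermediate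
13 | trans-fused 4β-hydroxy-5α-H-daucane-6,10-dione | C[C@H]1CC(=O)[C@@]2(C)CC[C@@](O)(C(C)C)[C@@H]2C(=O)C1 | intermediate
14 | 4β,6α-dihydroxy-5α-H-daucan-10-one | C[C@H]1CC(=O)[C@@]2(C)CC[C@@](O)(C(C)C)[C@@H]2[C@@H](O)C1 | intermediate
15 | 4-(tert-butyldimethylsilyloxy)benzoic acid | OC(=O)c1ccc(O[Si](C)(C)C(C)(C)C)cc1 | starting material
16 | 6α-[4-(tert-butyldimethylsilyloxy)benzoyloxy]-4β-hydroxy-5α-H-daucan-10-one | C[C@H]1CC(=O)[C@@]2(C)CC[C@@](O)(C(C)C)[C@@H]2[C@@H](OC(=O)c2ccc(O[Si](C)(C)C(C)(C)C)cc2)C1 | intermediate
17 | 6α-[4-(tert-butyldimethylsilyloxy)benzoyloxy]-4β-hydroxydauc-8-en-10-one | CC1=CC(=O)[C@@]2(C)CC[C@@](O)(C(C)C)[C@@H]2[C@@H](OC(=O)c2ccc(O[Si](C)(C)C(C)(C)C)cc2)C1 | intermediate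
18 | (3R,3aS,4S,8aS)-3-hydroxy-6,8a-dimethyl-8-oxo-3-(propan-2-yl)-1,2,3,3a,4,5,8,8a-octahydroazulen-4-yl 4-hydroxybenzoate | CC1=CC(=O)[C@@]2(C)CC[C@@](O)(C(C)C)[C@@H]2[C@@H](OC(=O)c2ccc(O)cc2)C1 | target

Total steps: 13. Longest linear sequence: 13 steps (1 → 18); 3 and 15 enter as purchased materials.

**Steps most likely to fail**

Step 3. The two enantiomers of 4 may be reduced at too similar rates (the exo bias of the substrate can override the catalyst), so the recovered ketone would be of insufficient enantiomeric purity. The fallback is a covalent resolution that sets out from racemic 4. Lithiated (S)-N,S-dimethyl-S-phenylsulfoximine (n-BuLi, THF, −78 °C) should add to the exo face of the ketone to give two diastereomers, separable by chromatography: the β-hydroxysulfoximine of the wanted enantiomer F1 and the β-hydroxysulfoximine of the unwanted enantiomer F2. Thermolysis of F1 (toluene, reflux) should release the sulfoximine and return the route at 5.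

Step 9. Retro-aldol cleavage or dehydration of the tertiary β-hydroxy ketone may outrun enolisation at the hindered C5, since both side reactions start from the free hydroxyl or its alkoxide. The fallback sets out from 12 and masks the hydroxyl: N-(trimethylsilyl)imidazole in CH2Cl2 should give the cis-fused 4-O-trimethylsilyl ether F3. Epimerisation with DBU in toluene at 80 °C (or catalytic t-BuOK) should then give the trans-fused 4-O-trimethylsilyl ether F4. Brief K2CO3/MeOH at 0 °C removes the silyl group and comes back to the route at 13.

Step 7. Hydride attack at C3 has to come from the concave face next to the OTMS groups, and may be too slow or be replaced by base-induced side reactions. The fallback avoids the SN2 event and sets out from 9. LiNEt2 (Et2O/hexane, reflux) should abstract an exo proton at C2 and open the C3–O bond to give the allylic tertiary alcohol F5 (C2=C3, 4β-OH). Hydrogenation (H2, PtO2, EtOAc) then returns the route at 10.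

Further compounds
F1 | step 3 | β-hydroxysulfoximine from 5 and (S)-N,S-dimethyl-S-phenylsulfoximine (C4: exo CH2S, endo OH) | C[C@]12CC[C@](O)(C[S@@](=O)(=NC)c3ccccc3)[C@H]1[C@]4(O[Si](C)(C)C)C[C@@H](C)C[C@]24O[Si](C)(C)C
F2 | step 3 | diastereomeric β-hydroxysulfoximine from the enantiomer of 5 | C[C@@]12CC[C@@](O)(C[S@@](=O)(=NC)c3ccccc3)[C@@H]1[C@@]4(O[Si](C)(C)C)C[C@H](C)C[C@@]24O[Si](C)(C)C
F3 | step 9 | 4-O-trimethylsilyl ether of cis-fused diketone 12 | C[C@H]1CC(=O)[C@@]2(C)CC[C@@](O[Si](C)(C)C)(C(C)C)[C@H]2C(=O)C1
F4 | step 9 | 4-O-trimethylsilyl ether of trans-fused diketone 13 | C[C@H]1CC(=O)[C@@]2(C)CC[C@@](O[Si](C)(C)C)(C(C)C)[C@@H]2C(=O)C1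
F5 | step 7 | allylic tertiary alcohol (C2=C3, 4β-hydroxy-4α-isopropyl, bis-TMS ether) | C[C@]12C=C[C@@](O)(C(C)C)[C@H]1[C@]3(O[Si](C)(C)C)C[C@@H](C)C[C@]23O[Si](C)(C)C
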